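## Retrosynthetic overview

1. The C6 aryl ester and C2 acetate are installed last; both carbinols come from ketones by reductions directed by the tertiary C4 hydroxyl.
2. The seven-membered ring is formed second, by ring-closing metathesis of a C1 allyl group with a methallyl ketone arm on C5 (C8=C9).
3. The C4 carbinol comes from isopropylcerium addition to a cyclopentanone; the C1 quaternary centre comes from Pd-catalysed decarboxylative allylation. Both occur anti to the C5 substituent.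
4. The key C5–C6 bond is made by intermolecular Michael addition of lithiated 2-(2-methylallyl)-1,3-dithiane to (R)-4-silyloxy-2-methylcyclopent-2-enone, anti to the silyloxy group.
5. The five-membered ring is formed first, by Piancatelli rearrangement of 1-(furan-2-yl)ethanol, and resolved with a lipase.

Assumption and convention: the lipase acylates the (R)-enantiomer of the racemic hydroxy enone (the usual preference for 4-hydroxycyclopent-2-enones). Carotane numbering of the target is used for every intermediate (C1 methyl-bearing ring-fusion carbon, C2 acetoxy carbon, C4 isopropyl carbinol, C5 ring-fusion CH, C6 aroyloxy carbon, C8=C9 alkene); β is the face of the C1 methyl, α the opposite face.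

## Route

Step 1
Reactants: 1 (±)-1-(furan-2-yl)ethan-1-ol
Product: 3 (±)-4-hydroxy-2-methylcyclopent-2-en-1-one, via (±)-trans-4-hydroxy-5-methylcyclopent-2-en-1-one 2 (not isolated)
Conditions: H2O, NaOAc/AcOH buffer (pH 5), 110 °C (sealed); then K2HPO4 to pH 8, 100 °C
Reagents that add atoms: water, O
Why: Piancatelli rearrangement (furyl carbinol to oxocarbenium ion, water addition, ring opening, conrotatory 4π electrocyclisation) gives the trans-4-hydroxy-5-methyl enone, which at pH 8 isomerises by dehydration/rehydration to the more stable 2-methyl enone; the product is racemic and is resolved in step 2.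

Step 2
Reactants: 3 (±)-4-hydroxy-2-methylcyclopent-2-en-1-one
Product: 4 (1R)-3-methyl-4-oxocyclopent-2-en-1-yl acetate
Conditions: Burkholderia cepacia lipase (lipase PS), vinyl acetate, MTBE, 30 °C, stopped near 45 % conversion; chromatography removes the unreacted (S)-alcohol
Reagents that add atoms: vinyl acetate, CC(=O)OC=C
Why: Lipase-catalysed kinetic resolution by enantioselective transesterification acylates only the (R)-alcohol and so fixes the absolute configuration of the route.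

Step 3
Reactants: 4 (1R)-3-methyl-4-oxocyclopent-2-en-1-yl acetate
Product: 5 (4R)-4-hydroxy-2-methylcyclopent-2-en-1-one
Conditions: lipase PS, KH2PO4/K2HPO4 buffer (pH 7), 30 °C
Reagents that add atoms: none
Why: Enzymatic ester hydrolysis at neutral pH avoids base-induced β-elimination of the 4-oxygen substituent and, since the (R)-acetate is the fast-reacting enantiomer, upgrades the ee without touching the stereocentre.

Step 4
Reactants: 5 (4R)-4-hydroxy-2-methylcyclopent-2-en-1-one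
Product: 6 (4R)-4-[(tert-butyldimethylsilyl)oxy]-2-methylcyclopent-2-en-1-one
Conditions: TBSCl, imidazole, DMF, 0 → 25 °C
Reagents that add atoms: TBSCl, CC(C)(C)[Si](C)(C)Cl
Why: Silyl ether formation protects the alcohol and supplies the bulky α-face group that directs the Michael addition to the β face.

Step 5
Reactants: 7 1,3-dithiane; 8 3-chloro-2-methylprop-1-ene
Product: 10 2-(2-methylprop-2-en-1-yl)-1,3-dithiane, via 2-lithio-1,3-dithiane 9 (not isolated)
Conditions: n-BuLi, THF, −30 °C; then 8, −78 → 0 °C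
Reagents that add atoms: none
Why: Corey–Seebach alkylation of the sulfur-stabilised carbanion with the reactive allylic chloride gives the acyl-anion equivalent that carries C6, C7, C8 and the C8 methyl.

Step 6
Reactants: 10 2-(2-methylprop-2-en-1-yl)-1,3-dithiane; 6 (4R)-4-[(tert-butyldimethylsilyl)oxy]-2-methylcyclopent-2-en-1-one
Product: 13 prop-2-en-1-yl (3R,4R)-4-[(tert-butyldimethylsilyl)oxy]-2-methyl-3-[2-(2-methylprop-2-en-1-yl)-1,3-dithian-2-yl]cyclopent-1-en-1-yl carbonate, via 2-lithio-2-(2-methylprop-2-en-1-yl)-1,3-dithiane 11 (not isolated), via lithium enolate of the 1,4-adduct 12 (not isolated)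
Conditions: n-BuLi, THF, −30 °C; HMPA (2.5 equiv), then 6, −78 °C; allyl chloroformate, −78 → −40 °C
Reagents that add atoms: allyl chloroformate, C=CCOC(=O)Cl
Why: Michael addition of the sulfur-stabilised carbanion (HMPA favours 1,4- over 1,2-addition) forms the C5–C6 bond on the enone face anti to the C4 silyloxy group, setting C5 with C6 on the β face, and O-acylation stores the regiodefined tetrasubstituted enolate as its allyl enol carbonate.

Step 7
Reactants: 13 the allyl enol carbonate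
Product: 14 (2R,3R,4R)-4-[(tert-butyldimethylsilyl)oxy]-2-methyl-3-[2-(2-methylprop-2-en-1-yl)-1,3-dithian-2-yl]-2-(prop-2-en-1-yl)cyclopentan-1-one
Conditions: Pd(PPh3)4 (5 mol %), THF, 25 °C
Reagents that add atoms: none
Why: Tsuji decarboxylative allylation (zerovalent palladium ionises the allyl carbonate, CO2 is lost, and the enolate is allylated at carbon under neutral conditions) builds the C1 quaternary centre with the allyl group entering anti to the bulky C5 dithianyl group, so allyl is α and methyl β.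

Step 8
Reactants: 14 the cyclopentanone
Product: 15 (6R,7R,8R)-8-[(tert-butyldimethylsilyl)oxy]-6-methyl-7-[2-(2-methylprop-2-en-1-yl)-1,3-dithian-2-yl]-6-(prop-2-en-1-yl)-1,4-dioxaspiro[4.4]nonane
Conditions: 1,2-bis(trimethylsilyloxy)ethane, TMSOTf (5 mol %), CH2Cl2, −78 → −20 °C
Reagents that add atoms: 1,2-bis(trimethylsilyloxy)ethane, C[Si](C)(C)OCCO[Si](C)(C)C
Why: Noyori ketalisation masks the C2 ketone under aprotic low-temperature conditions, so that the C4 ketone made in step 10 is not part of an enolised 1,3-diketone; the silyl ether, dithiane and alkenes are untouched and no stereocentre changes.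

Step 9
Reactants: 15 the silyl ether ketal
Product: 16 (7R,8R,9R)-9-methyl-8-[2-(2-methylprop-2-en-1-yl)-1,3-dithian-2-yl]-9-(prop-2-en-1-yl)-1,4-dioxaspiro[4.4]nonan-7-ol
Conditions: TBAF, THF, 25 °C
Reagents that add atoms: none
Why: Fluoride-mediated desilylation frees the temporary C4 hydroxyl, and with C2 ketalised there is no β-elimination pathway.

Step 10
Reactants: 16 the C4 alcohol
Product: 17 (8R,9R)-9-methyl-8-[2-(2-methylprop-2-en-1-yl)-1,3-dithian-2-yl]-9-(prop-2-en-1-yl)-1,4-dioxaspiro[4.4]nonan-7-one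
Conditions: (COCl)2, DMSO, CH2Cl2, −78 °C; then Et3N, −78 → −20 °C
Reagents that add atoms: none
Why: Swern oxidation (activated DMSO tolerates the dithiane) gives the C4 ketone; the C5 hydrogen is flanked by two fully substituted carbons and is not epimerised by the brief cold amine treatment.

Step 11
Reactants: 17 the C4 ketone
Product: 18 (7R,8R,9R)-9-methyl-8-[2-(2-methylprop-2-en-1-yl)-1,3-dithian-2-yl]-7-(propan-2-yl)-9-(prop-2-en-1-yl)-1,4-dioxaspiro[4.4]nonan-7-ol
Conditions: CeCl3 (anhydrous), i-PrMgCl, THF, −78 → 0 °C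
Reagents that add atoms: isopropylmagnesium chloride, CC(C)[Mg]Cl
Why: Imamoto organocerium 1,2-addition proceeds without enolisation or β-hydride reduction and from the α face, opposite the bulky C5 dithianyl substituent, giving the 4β-hydroxy-4α-isopropyl (4R) carbinol.

Step 12
Reactants: 18 the tertiary alcohol
Product: 19 1-[(6R,7R,8R)-8-hydroxy-6-methyl-8-(propan-2-yl)-6-(prop-2-en-1-yl)-1,4-dioxaspiro[4.4]nonan-7-yl]-3-methylbut-3-en-1-one
Conditions: PhI(OCOCF3)2, MeCN/H2O (9:1), 0 °C, 10 min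
Reagents that add atoms: water, O
Why: Stork–Zhao oxidative dithiane hydrolysis with the hypervalent iodine reagent is fast at 0 °C and unmasks the C6 ketone while alkenes, ketal and tertiary alcohol survive.

Step 13
Reactants: 19 the dienyl hydroxy ketone
Product: 20 (3'R,3a'R,8a'R)-3'-hydroxy-6',8a'-dimethyl-3'-(propan-2-yl)-2',3',3a',5',8',8a'-hexahydro-4'H-spiro[1,3-dioxolane-2,1'-azulen]-4'-one
Conditions: second-generation Grubbs catalyst (H2IMes)(PCy3)Cl2Ru=CHPh (5 mol %), CH2Cl2 (0.002 M), 40 °C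
Reagents that add atoms: none
Why: Ring-closing metathesis of the allyl and methallyl alkenes closes the seven-membered ring as the trisubstituted C8=C9 alkene, the trans ring fusion being fixed by the existing C1 and C5 configurations.

Step 14
Reactants: 20 the bicyclic hydroxy ketone
Product: 21 (3'R,3a'S,4'S,8a'R)-6',8a'-dimethyl-3'-(propan-2-yl)-3',3a',4',5',8',8a'-hexahydro-2'H-spiro[1,3-dioxolane-2,1'-azulene]-3',4'-diol
Conditions: Me4N[BH(OAc)3], MeCN/AcOH (1:1), −30 → 0 °C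
Reagents that add atoms: none
Why: Evans–Saksena hydroxyl-directed reduction delivers hydride from the boron-bound C4 oxygen to the β face of the C6 ketone, giving the 6α (6S) alcohol as the anti-1,3-diol.

Step 15
Reactants: 22 4-hydroxybenzoic acid
Product: 24 4-[(tert-butyldimethylsilyl)oxy]benzoic acid, via tert-butyldimethylsilyl 4-[(tert-butyldimethylsilyl)oxy]benzoate 23 (not isolated)
Conditions: TBSCl (2.2 equiv), imidazole, DMF, 25 °C; then AcOH/THF/H2O, 25 °C
Reagents that add atoms: TBSCl, CC(C)(C)[Si](C)(C)Cl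
Why: Bis-silylation followed by selective mild hydrolysis of the labile silyl ester gives the phenol-protected acid.

Step 16
Reactants: 21 the diol; 24 4-[(tert-butyldimethylsilyl)oxy]benzoic acid
Product: 25 (3'R,3a'S,4'S,8a'R)-3'-hydroxy-6',8a'-dimethyl-3'-(propan-2-yl)-3',3a',4',5',8',8a'-hexahydro-2'H-spiro[1,3-dioxolane-2,1'-azulen]-4'-yl 4-[(tert-butyldimethylsilyl)oxy]benzoate
Conditions: DCC, DMAP, CH2Cl2, 25 °C
Reagents that add atoms: none
Why: Steglich esterification acylates the secondary C6 hydroxyl with retention while the hindered tertiary C4 hydroxyl does not react.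

Step 17
Reactants: 25 the ketal ester
Product: 26 (3R,3aS,4S,8aR)-3-hydroxy-6,8a-dimethyl-1-oxo-3-(propan-2-yl)-1,2,3,3a,4,5,8,8a-octahydroazulen-4-yl 4-[(tert-butyldimethylsilyl)oxy]benzoate
Conditions: PPTS, acetone/H2O (10:1), 50 °C
Reagents that add atoms: water, O
Why: Mild acid-catalysed acetal hydrolysis releases the C2 ketone without dehydrating the tertiary alcohol or cleaving the aryl silyl ether or the esters.

Step 18
Reactants: 26 the C2 ketone
Product: 27 (1S,3R,3aS,4S,8aR)-1,3-dihydroxy-6,8a-dimethyl-3-(propan-2-yl)-1,2,3,3a,4,5,8,8a-octahydroazulen-4-yl 4-[(tert-butyldimethylsilyl)oxy]benzoate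
Conditions: Me4N[BH(OAc)3], MeCN/AcOH (1:1), −20 → 0 °C
Reagents that add atoms: none
Why: A second Evans–Saksena reduction delivers hydride from the boron-bound C4 oxygen across the five-membered ring to the β face of C2, giving the trans-1,3-diol with the 2α (2S) hydroxyl.

Step 19
Reactants: 27 the C2 alcohol
Product: 28 (1S,3R,3aS,4S,8aR)-1-(acetyloxy)-3-hydroxy-6,8a-dimethyl-3-(propan-2-yl)-1,2,3,3a,4,5,8,8a-octahydroazulen-4-yl 4-[(tert-butyldimethylsilyl)oxy]benzoate
Conditions: Ac2O, pyridine, DMAP (cat.), CH2Cl2, 0 → 25 °C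
Reagents that add atoms: acetic anhydride, CC(=O)OC(C)=O
Why: DMAP-catalysed acetylation esterifies the secondary C2 hydroxyl with retention while the tertiary C4 hydroxyl is inert.

Step 20
Reactants: 28 the silyl-protected acetate
Product: 29 (1S,3R,3aS,4S,8aR)-1-(acetyloxy)-3-hydroxy-6,8a-dimethyl-3-(propan-2-yl)-1,2,3,3a,4,5,8,8a-octahydroazulen-4-yl 4-hydroxybenzoate (CNP0275279.1)
Conditions: TBAF, AcOH, THF, 0 °C
Reagents that add atoms: none
Why: Acetic-acid-buffered fluoride cleavage of the aryl silyl ether frees the phenol without acyl transfer or ester cleavage.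

## Compound list

1 | (±)-1-(furan-2-yl)ethan-1-ol | CC(O)c1ccco1 | starting material
2 | (±)-trans-4-hydroxy-5-methylcyclopent-2-en-1-one ((4S,5R) enantiomer drawn) | C[C@@H]1[C@@H](O)C=CC1=O | intermediate (not isolated)
3 | (±)-4-hydroxy-2-methylcyclopent-2-en-1-one | CC1=CC(O)CC1=O | intermediate
4 | (1R)-3-methyl-4-oxocyclopent-2-en-1-yl acetate | CC1=C[C@H](OC(C)=O)CC1=O | intermediate
5 | (4R)-4-hydroxy-2-methylcyclopent-2-en-1-one | CC1=C[C@H](O)CC1=O | intermediate
6 | (4R)-4-[(tert-butyldimethylsilyl)oxy]-2-methylcyclopent-2-en-1-one | CC1=C[C@H](O[Si](C)(C)C(C)(C)C)CC1=O | intermediate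
7 | 1,3-dithiane | C1CSCSC1 | starting material
8 | 3-chloro-2-methylprop-1-ene | CC(=C)CCl | starting material
9 | 2-lithio-1,3-dithiane | [Li]C1SCCCS1 | intermediate (not isolated)
10 | 2-(2-methylprop-2-en-1-yl)-1,3-dithiane | CC(=C)CC1SCCCS1 | intermediate
11 | 2-lithio-2-(2-methylprop-2-en-1-yl)-1,3-dithiane | [Li]C1(CC(C)=C)SCCCS1 | intermediate (not isolated)
12 | lithium (3R,4R)-4-[(tert-butyldimethylsilyl)oxy]-2-methyl-3-[2-(2-methylprop-2-en-1-yl)-1,3-dithian-2-yl]cyclopent-1-en-1-olate | CC1=C(O[Li])C[C@@H](O[Si](C)(C)C(C)(C)C)[C@@H]1C2(CC(C)=C)SCCCS2 | intermediate (not isolated)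
13 | prop-2-en-1-yl (3R,4R)-4-[(tert-butyldimethylsilyl)oxy]-2-methyl-3-[2-(2-methylprop-2-en-1-yl)-1,3-dithian-2-yl]cyclopent-1-en-1-yl carbonate | CC1=C(OC(=O)OCC=C)C[C@@H](O[Si](C)(C)C(C)(C)C)[C@@H]1C2(CC(C)=C)SCCCS2 | intermediate
14 | (2R,3R,4R)-4-[(tert-butyldimethylsilyl)oxy]-2-methyl-3-[2-(2-methylprop-2-en-1-yl)-1,3-dithian-2-yl]-2-(prop-2-en-1-yl)cyclopentan-1-one | C=CC[C@@]1(C)C(=O)C[C@@H](O[Si](C)(C)C(C)(C)C)[C@@H]1C2(CC(C)=C)SCCCS2 | intermediate
15 | (6R,7R,8R)-8-[(tert-butyldimethylsilyl)oxy]-6-methyl-7-[2-(2-methylprop-2-en-1-yl)-1,3-dithian-2-yl]-6-(prop-2-en-1-yl)-1,4-dioxaspiro[4.4]nonane | C=CC[C@@]1(C)C2(OCCO2)C[C@@H](O[Si](C)(C)C(C)(C)C)[C@@H]1C3(CC(C)=C)SCCCS3 | intermediate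
16 | (7R,8R,9R)-9-methyl-8-[2-(2-methylprop-2-en-1-yl)-1,3-dithian-2-yl]-9-(prop-2-en-1-yl)-1,4-dioxaspiro[4.4]nonan-7-ol | C=CC[C@@]1(C)C2(OCCO2)C[C@@H](O)[C@@H]1C3(CC(C)=C)SCCCS3 | intermediate
17 | (8R,9R)-9-methyl-8-[2-(2-methylprop-2-en-1-yl)-1,3-dithian-2-yl]-9-(prop-2-en-1-yl)-1,4-dioxaspiro[4.4]nonan-7-one | C=CC[C@@]1(C)C2(OCCO2)CC(=O)[C@@H]1C3(CC(C)=C)SCCCS3 | intermediate
18 | (7R,8R,9R)-9-methyl-8-[2-(2-methylprop-2-en-1-yl)-1,3-dithian-2-yl]-7-(propan-2-yl)-9-(prop-2-en-1-yl)-1,4-dioxaspiro[4.4]nonan-7-ol | C=CC[C@@]1(C)C2(OCCO2)C[C@@](O)(C(C)C)[C@@H]1C3(CC(C)=C)SCCCS3 | intermediate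
19 | 1-[(6R,7R,8R)-8-hydroxy-6-methyl-8-(propan-2-yl)-6-(prop-2-en-1-yl)-1,4-dioxaspiro[4.4]nonan-7-yl]-3-methylbut-3-en-1-one | C=CC[C@@]1(C)C2(OCCO2)C[C@@](O)(C(C)C)[C@@H]1C(=O)CC(C)=C | intermediate
20 | (3'R,3a'R,8a'R)-3'-hydroxy-6',8a'-dimethyl-3'-(propan-2-yl)-2',3',3a',5',8',8a'-hexahydro-4'H-spiro[1,3-dioxolane-2,1'-azulen]-4'-one (trans-fused; C2 ketal, 4β-OH, C6 ketone) | O1CCOC12C[C@@](O)(C(C)C)[C@@H]3C(=O)CC(C)=CC[C@@]23C | intermediate
21 | (3'R,3a'S,4'S,8a'R)-6',8a'-dimethyl-3'-(propan-2-yl)-3',3a',4',5',8',8a'-hexahydro-2'H-spiro[1,3-dioxolane-2,1'-azulene]-3',4'-diol (4β,6α-diol) | O1CCOC12C[C@@](O)(C(C)C)[C@@H]3[C@@H](O)CC(C)=CC[C@@]23C | intermediate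
22 | 4-hydroxybenzoic acid | OC(=O)c1ccc(O)cc1 | starting material
23 | tert-butyldimethylsilyl 4-[(tert-butyldimethylsilyl)oxy]benzoate | CC(C)(C)[Si](C)(C)OC(=O)c1ccc(O[Si](C)(C)C(C)(C)C)cc1 | intermediate (not isolated)
24 | 4-[(tert-butyldimethylsilyl)oxy]benzoic acid | OC(=O)c1ccc(O[Si](C)(C)C(C)(C)C)cc1 | intermediate
25 | (3'R,3a'S,4'S,8a'R)-3'-hydroxy-6',8a'-dimethyl-3'-(propan-2-yl)-3',3a',4',5',8',8a'-hexahydro-2'H-spiro[1,3-dioxolane-2,1'-azulen]-4'-yl 4-[(tert-butyldimethylsilyl)oxy]benzoate | O1CCOC12C[C@@](O)(C(C)C)[C@@H]3[C@@H](OC(=O)c4ccc(O[Si](C)(C)C(C)(C)C)cc4)CC(C)=CC[C@@]23C | intermediate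
26 | (3R,3aS,4S,8aR)-3-hydroxy-6,8a-dimethyl-1-oxo-3-(propan-2-yl)-1,2,3,3a,4,5,8,8a-octahydroazulen-4-yl 4-[(tert-butyldimethylsilyl)oxy]benzoate | O=C1C[C@@](O)(C(C)C)[C@@H]2[C@@H](OC(=O)c3ccc(O[Si](C)(C)C(C)(C)C)cc3)CC(C)=CC[C@@]12C | intermediate
27 | (1S,3R,3aS,4S,8aR)-1,3-dihydroxy-6,8a-dimethyl-3-(propan-2-yl)-1,2,3,3a,4,5,8,8a-octahydroazulen-4-yl 4-[(tert-butyldimethylsilyl)oxy]benzoate | O[C@H]1C[C@@](O)(C(C)C)[C@@H]2[C@@H](OC(=O)c3ccc(O[Si](C)(C)C(C)(C)C)cc3)CC(C)=CC[C@@]12C | intermediate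
28 | (1S,3R,3aS,4S,8aR)-1-(acetyloxy)-3-hydroxy-6,8a-dimethyl-3-(propan-2-yl)-1,2,3,3a,4,5,8,8a-octahydroazulen-4-yl 4-[(tert-butyldimethylsilyl)oxy]benzoate | CC(=O)O[C@H]1C[C@@](O)(C(C)C)[C@@H]2[C@@H](OC(=O)c3ccc(O[Si](C)(C)C(C)(C)C)cc3)CC(C)=CC[C@@]12C | intermediate
29 | (1S,3R,3aS,4S,8aR)-1-(acetyloxy)-3-hydroxy-6,8a-dimethyl-3-(propan-2-yl)-1,2,3,3a,4,5,8,8a-octahydroazulen-4-yl 4-hydroxybenzoate | CC(=O)O[C@H]1C[C@@](O)(C(C)C)[C@@H]2[C@@H](OC(=O)c3ccc(O)cc3)CC(C)=CC[C@@]12C | target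

## Step count and risk

Total step count: 20. Longest linear sequence: 18 steps (steps 1–4, 6–14 and 16–20; steps 5 and 15 prepare side fragments).

**Step 6 (Michael addition of the tertiary dithianyl anion and enolate trapping).** The crowded carbanion may add 1,2 or not at all to the α-methyl enone. The fallback sets out from 6 (with 9, generated from 7 as in step 5) and comes back at 15. It forms the C5–C6 bond with the smaller secondary anion and attaches C7 afterwards.
- 9 is added to 6 in THF/HMPA at −78 °C to give lithium (3R,4R)-4-[(tert-butyldimethylsilyl)oxy]-3-(1,3-dithian-2-yl)-2-methylcyclopent-1-en-1-olate F1.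
- Allyl chloroformate traps it as prop-2-en-1-yl (3R,4R)-4-[(tert-butyldimethylsilyl)oxy]-3-(1,3-dithian-2-yl)-2-methylcyclopent-1-en-1-yl carbonate F2.
- Pd(PPh3)4 in THF converts this into (2R,3R,4R)-4-[(tert-butyldimethylsilyl)oxy]-3-(1,3-dithian-2-yl)-2-methyl-2-(prop-2-en-1-yl)cyclopentan-1-one F3.
- Noyori ketalisation as in step 8 gives (6R,7R,8R)-8-[(tert-butyldimethylsilyl)oxy]-7-(1,3-dithian-2-yl)-6-methyl-6-(prop-2-en-1-yl)-1,4-dioxaspiro[4.4]nonane F4.
- t-BuLi in THF/HMPA at −78 °C removes the dithiane C–H to give the 2-lithio-1,3-dithian-2-yl derivative of that ketal F5, and alkylation with 8 gives 15.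

**Step 11 (isopropyl addition to the ketone next to the dithiane carbon).** The neopentyl-type ketone may resist the bulky secondary nucleophile. The fallback sets out from 15 and comes back at 19. It removes the bulk first, so the isopropylcerium reagent meets a ketone whose C5 substituent is only a secondary ether carbon.
- PhI(OCOCF3)2 in aqueous MeCN converts 15 into 1-[(6R,7R,8R)-8-[(tert-butyldimethylsilyl)oxy]-6-methyl-6-(prop-2-en-1-yl)-1,4-dioxaspiro[4.4]nonan-7-yl]-3-methylbut-3-en-1-one F6.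
- NaBH4 in MeOH gives the corresponding 3-methylbut-3-en-1-ol (carbinol epimers, of no consequence) F7.
- NaH, 4-methoxybenzyl chloride and Bu4NI in DMF give its 4-methoxybenzyl ether F8.
- TBAF gives the ring alcohol 8-{1-[(4-methoxybenzyl)oxy]-3-methylbut-3-en-1-yl}-9-methyl-9-(prop-2-en-1-yl)-1,4-dioxaspiro[4.4]nonan-7-ol F9.
- Swern oxidation gives the corresponding nonan-7-one F10.
- CeCl3/i-PrMgCl adds anti to the C5 side chain to give the 7-(propan-2-yl)-nonan-7-ol F11.
- DDQ in CH2Cl2/pH 7 buffer removes the benzyl ether to give the diol 8-(1-hydroxy-3-methylbut-3-en-1-yl)-9-methyl-7-(propan-2-yl)-9-(prop-2-en-1-yl)-1,4-dioxaspiro[4.4]nonan-7-ol F12.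
- Dess–Martin periodinane (NaHCO3-buffered) oxidises only the secondary alcohol and gives 19.

**Step 18 (hydride delivery to the neopentyl C2 ketone from the hindered tertiary C4 hydroxyl).** Ligand exchange at the tertiary alcohol may be too slow and leave the ketone unreduced. The fallback sets out from 26 and comes back at 27. It replaces substrate-directed delivery by reagent control: Corey–Bakshi–Shibata reduction with (R)-2-methyl-CBS-oxazaborolidine and catecholborane in toluene at −78 → −40 °C. Catecholborane leaves the ring alkene alone. The catalyst distinguishes the quaternary C1 flank from the C3 methylene flank, and the (R)-catalyst gives the (2S)-alcohol 27 directly. No new compound is formed.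

## Further compounds

F1 | step 6 | lithium (3R,4R)-4-[(tert-butyldimethylsilyl)oxy]-3-(1,3-dithian-2-yl)-2-methylcyclopent-1-en-1-olate | CC1=C(O[Li])C[C@@H](O[Si](C)(C)C(C)(C)C)[C@@H]1C2SCCCS2
F2 | step 6 | prop-2-en-1-yl (3R,4R)-4-[(tert-butyldimethylsilyl)oxy]-3-(1,3-dithian-2-yl)-2-methylcyclopent-1-en-1-yl carbonate | CC1=C(OC(=O)OCC=C)C[C@@H](O[Si](C)(C)C(C)(C)C)[C@@H]1C2SCCCS2
F3 | step 6 | (2R,3R,4R)-4-[(tert-butyldimethylsilyl)oxy]-3-(1,3-dithian-2-yl)-2-methyl-2-(prop-2-en-1-yl)cyclopentan-1-one | C=CC[C@@]1(C)C(=O)C[C@@H](O[Si](C)(C)C(C)(C)C)[C@@H]1C2SCCCS2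
F4 | step 6 | (6R,7R,8R)-8-[(tert-butyldimethylsilyl)oxy]-7-(1,3-dithian-2-yl)-6-methyl-6-(prop-2-en-1-yl)-1,4-dioxaspiro[4.4]nonane | C=CC[C@@]1(C)C2(OCCO2)C[C@@H](O[Si](C)(C)C(C)(C)C)[C@@H]1C3SCCCS3
F5 | step 6 | 2-lithio-1,3-dithian-2-yl derivative of that ketal | C=CC[C@@]1(C)C2(OCCO2)C[C@@H](O[Si](C)(C)C(C)(C)C)[C@@H]1C3([Li])SCCCS3
F6 | step 11 | 1-[(6R,7R,8R)-8-[(tert-butyldimethylsilyl)oxy]-6-methyl-6-(prop-2-en-1-yl)-1,4-dioxaspiro[4.4]nonan-7-yl]-3-methylbut-3-en-1-one | C=CC[C@@]1(C)C2(OCCO2)C[C@@H](O[Si](C)(C)C(C)(C)C)[C@@H]1C(=O)CC(C)=C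
F7 | step 11 | 1-[8-[(tert-butyldimethylsilyl)oxy]-6-methyl-6-(prop-2-en-1-yl)-1,4-dioxaspiro[4.4]nonan-7-yl]-3-methylbut-3-en-1-ol (ring stereocentres as in 15, carbinol epimers) | C=CC[C@@]1(C)C2(OCCO2)C[C@@H](O[Si](C)(C)C(C)(C)C)[C@@H]1C(O)CC(C)=C
F8 | step 11 | 4-methoxybenzyl ether of that alcohol (ring stereocentres as in 15) | C=CC[C@@]1(C)C2(OCCO2)C[C@@H](O[Si](C)(C)C(C)(C)C)[C@@H]1C(OCc3ccc(OC)cc3)CC(C)=C
F9 | step 11 | 8-{1-[(4-methoxybenzyl)oxy]-3-methylbut-3-en-1-yl}-9-methyl-9-(prop-2-en-1-yl)-1,4-dioxaspiro[4.4]nonan-7-ol (ring stereocentres as in 16) | C=CC[C@@]1(C)C2(OCCO2)C[C@@H](O)[C@@H]1C(OCc3ccc(OC)cc3)CC(C)=C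
F10 | step 11 | 8-{1-[(4-methoxybenzyl)oxy]-3-methylbut-3-en-1-yl}-9-methyl-9-(prop-2-en-1-yl)-1,4-dioxaspiro[4.4]nonan-7-one (ring stereocentres as in 17) | C=CC[C@@]1(C)C2(OCCO2)CC(=O)[C@@H]1C(OCc3ccc(OC)cc3)CC(C)=C
F11 | step 11 | 8-{1-[(4-methoxybenzyl)oxy]-3-methylbut-3-en-1-yl}-9-methyl-7-(propan-2-yl)-9-(prop-2-en-1-yl)-1,4-dioxaspiro[4.4]nonan-7-ol (ring stereocentres as in 18) | C=CC[C@@]1(C)C2(OCCO2)C[C@@](O)(C(C)C)[C@@H]1C(OCc3ccc(OC)cc3)CC(C)=C
F12 | step 11 | 8-(1-hydroxy-3-methylbut-3-en-1-yl)-9-methyl-7-(propan-2-yl)-9-(prop-2-en-1-yl)-1,4-dioxaspiro[4.4]nonan-7-ol (ring stereocentres as in 18) | C=CC[C@@]1(C)C2(OCCO2)C[C@@](O)(C(C)C)[C@@H]1C(O)CC(C)=C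
F0 | step 18 | none | none
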